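These three neighbouring flasks differ in one setting, the equivalents of free base, and we ask what that does to the electrophile within the run.

    electrophile + nucleophile → acid set free + product (k1 = 0.22 L mol⁻¹ s⁻¹)
    nucleophile + acid set free ⇌ protonated nucleophile, settled at all times (K2 = 2200 L mol⁻¹)
    acid set free + free base ⇌ salt of the base (K3 = 2.2 × 10⁵ L mol⁻¹, k3 = 4.8 L mol⁻¹ s⁻¹)
    gas ⇌ nucleophile, rate k4*(csat - [nucleophile]) (k4 = 0.033 s⁻¹, csat = 17 mM)
    acid set free + free base ⇌ idle adduct, settled at all times (K5 = 13 L mol⁻¹)

| setting | south-east | south | south-west |
|---|---|---|---|
| electrophile | 41 mM | 41 mM | 41 mM |
| free base | 4.40 equiv | 1.10 equiv | 2.20 equiv |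
| gas | 17 mM (held) | 17 mM (held) | 17 mM (held) |
| time | 1.5 min | 1.5 min | 1.5 min |

- acid set free is meant together with its idle adduct
- at the start none of nucleophile is dissolved
- run time (south-east): 1.5 min

* part of the electrophile that has reacted at the end, south-east
* part of the electrophile that has reacted at the end, south
* part of the electrophile that has reacted at the end, south-west
* what raising the equivalents of free base from its lowest to its highest value here does to the part of the electrophile that has reacted (changes below 5 percentage points count as none) (no change / it falls / it rises)

Taking the electrophile as charged, it eats dissolved nucleophile at 0.00902 s⁻¹, less than the transfer coefficient 0.033 s⁻¹. The two together give 0.0420 s⁻¹, so the nucleophile climbs to a level of 13.4 mM, and the climb costs a lag of 23.3 s. At that level the electrophile falls pseudo-first-order, and we carry the tenfold time 13.1 min, the time it needs to fall by one power of ten. The run less the lag is 0.0852 of a power of ten, which gives 17.8% in south-east, 17.8% in south and 17.8% in south-west, since free base does not enter this reckoning.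

As a harsh case, let all the acid set free sit on the nucleophile, so that each electrophile costs two nucleophile. The same reckoning then gives 15.7%, a drop of 2.1 percentage points, less than the 5 points that counts. We therefore expect no change.

The forecast, stepped by hand, gives 16.9% in south-east, 16.3% in south and 16.7% in south-west, a little below ours, and no change, noting of the protonated nucleophile that “most of that is refilled by gas transfer”.

The simulation gives 17.1% in south-east, 16.5% in south and 16.8% in south-west, so no change, with a change of 0.64 points.

The south-west reading is 0.0799 of a power of ten, against our 0.0852. Its nucleophile stood at 12.4 mM after 1.50 min, against our level of 13.4 mM. Now read the same south-west flask, as a neighbouring flask, at 6.0 min. The same tenfold time and lag give 0.428 of a power of ten, so 62.7% reacted. The neighbouring flask, south-west read at that time, gives 64.3%, with nucleophile at 15.5 mM.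

(The numbers of this flask come from no measurement; the run is a simulation.)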